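**Plan**

1. Last cuts: the C8(coumarin)–CH= bond of the styryl arm (Heck coupling), with the styryl alpha-carbon traced back to the formyl carbon of aldehyde 16; earlier, the C6(coumarin)–CH= bond of a second styryl arm (Heck coupling).
2. Ring cut: in the cyclohex-3-ene ring (C1 = quaternary carbon with methyl and formyl, C2 = CH bearing the coumarin-6-yl group, C3=C4(Me), C5H2, C6H2) the C1–C2 bond is allylic, benzylic and alpha to the formyl group. A 1,3-shift of C1 from C2 back to C4 gives the cyclobutane C1–C6–C5–C4, whose C4 carries methyl and the (E)-2-arylvinyl arm C3=C2: a donor–acceptor 2-alkenylcyclobutanecarbaldehyde (12).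
3. Forward order: cyclobutane ring first ([2+2] photocycloaddition of ethylene to dimethylmaleic anhydride); anhydride to lactone to lactol to vinyl and hydroxymethyl arms; Heck coupling with 6-bromo-7-methoxycoumarin; oxidation; then ring expansion from four to six members; then methylenation and Heck coupling with 8-iodo-7-methoxycoumarin.
4. Stereochemistry: the cyclobutane stereocentres are erased in an achiral ring-opened enamine/allyl cation, so racemic 12 converges. Both ring stereocentres arise in the ring closure: formyl cis to aryl from the tether-enforced boat and the (E)-alkene, absolute configuration from the chiral phosphate. Both (E)-alkenes come from Heck reactions on vinyl groups at quaternary carbons.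

Key step: step 8

The enantiomer of TRIP is chosen to give the (1S,2S)-aldehyde 16.

**Route**

Step 1
Reactants: 1 2,3-dimethylmaleic anhydride; 2 ethylene
Product: 3 cis-1,5-dimethyl-3-oxabicyclo[3.2.0]heptane-2,4-dione (meso anhydride)
Conditions: ethylene (continuous stream), benzophenone (10 mol %), acetone, hν (medium-pressure Hg lamp, Pyrex), −30 °C
Reagents that add atoms: none
Why: Triplet-sensitised [2+2] photocycloaddition of a maleic anhydride to ethylene is a standard cyclobutane synthesis; the anhydride ring forces the cis fusion, the product is meso, and excess ethylene suppresses photodimerisation of 1.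

Step 2
Reactants: 3 meso anhydride
Product: 4 rac-cis-1,5-dimethyl-3-oxabicyclo[3.2.0]heptan-2-one
Conditions: NaBH4 (1.2 equiv), THF, 0 °C to rt; then 2 M HCl, rt
Reagents that add atoms: none
Why: Anhydride-to-lactone reduction (one carbonyl is reduced to the hydroxy acid, which lactonises on acidification); the symmetry of 3 means either carbonyl gives the same racemic cis-lactone.

Step 3
Reactants: 4 lactone
Product: 5 rac-cis-1,5-dimethyl-3-oxabicyclo[3.2.0]heptan-2-ol (lactol, anomer mixture)
Conditions: i-Bu2AlH (1.1 equiv), CH2Cl2, −78 °C; aqueous work-up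
Reagents that add atoms: none
Why: Partial reduction of a gamma-lactone to the lactol, the tetrahedral aluminate being stable at −78 °C; the anomeric centre is of no consequence.

Step 4
Reactants: 5 lactol
Product: 7 rac-cis-(2-ethenyl-1,2-dimethylcyclobutyl)methanol, via hydroxy aldehyde 6 (not isolated)
Conditions: Ph3PCH3Br (3 equiv), KOt-Bu (2.9 equiv), THF, 0 °C to 65 °C
Reagents that add atoms: methyltriphenylphosphonium bromide, C[P+](c1ccccc1)(c1ccccc1)c1ccccc1.[Br-]
Why: Wittig methylenation of a lactol through its open hydroxy aldehyde tautomer; the aldehyde has no alpha-hydrogen, so excess ylide cannot enolise it, and the cis relation of the two arms is kept.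

Step 5
Reactants: 8 5-bromo-2-hydroxy-4-methoxybenzaldehyde
Product: 10 6-bromo-7-methoxy-2H-chromen-2-one, via cinnamate ester 9 (not isolated)
Conditions: Ph3P=CHCO2Et (1.2 equiv), N,N-diethylaniline, 210 °C
Reagents that add atoms: ethyl (triphenylphosphoranylidene)acetate, CCOC(=O)C=P(c1ccccc1)(c1ccccc1)c1ccccc1
Why: Wittig olefination of a salicylaldehyde with a stabilised ylide, followed by thermal E/Z isomerisation and lactonisation, is the standard one-pot coumarin synthesis; the aryl bromide is inert.

Step 6
Reactants: 7 vinylcyclobutane alcohol; 10 6-bromo-7-methoxycoumarin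
Product: 11 rac-cis-6-{(E)-2-[2-(hydroxymethyl)-1,2-dimethylcyclobutyl]ethenyl}-7-methoxy-2H-chromen-2-one
Conditions: Pd(OAc)2 (5 mol %), P(o-tol)3 (12 mol %), Et3N (2 equiv), DMF, 100 °C
Reagents that add atoms: none
Why: Heck reaction of an aryl bromide with a monosubstituted alkene; because the allylic carbon is quaternary the only beta-hydrogens are benzylic, so only the (E)-styrene can form, the same pattern as Heck couplings of halocoumarins with 2-methylbut-3-en-2-ol.

Step 7
Reactants: 11 styryl alcohol
Product: 12 rac-cis-2-[(E)-2-(7-methoxy-2-oxo-2H-chromen-6-yl)ethenyl]-1,2-dimethylcyclobutane-1-carbaldehyde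
Conditions: Dess–Martin periodinane (1.3 equiv), CH2Cl2, 0 °C to rt
Reagents that add atoms: none
Why: Dess–Martin oxidation of a neopentyl primary alcohol under near-neutral conditions leaves the styrene, the lactone and the strained ring untouched; there is no alpha-hydrogen to epimerise.

Step 8
Reactants: 12 cyclobutanecarbaldehyde
Product: 16 (1S,2S)-2-(7-methoxy-2-oxo-2H-chromen-6-yl)-1,4-dimethylcyclohex-3-ene-1-carbaldehyde, via iminium ion 13 (not isolated), via enamine allyl cation 14 (not isolated), via product iminium ion 15 (not isolated)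
Conditions: Ph2CHNH2 (30 mol %), TRIP [3,3'-bis(2,4,6-triisopropylphenyl)-1,1'-binaphthyl-2,2'-diyl hydrogen phosphate] (10 mol %, antipode giving the (1S,2S)-aldehyde), toluene, 50 °C; then 1 M HCl, THF, rt
Reagents that add atoms: none
Why: Proposed new method: the aldehyde condenses with Ph2CHNH2 and the phosphoric acid protonates the imine, so that in iminium ion 13 the ring bond between the two quaternary carbons is a donor–acceptor bond (donor: the methyl- and styryl-bearing carbon; acceptor: the iminium-bearing carbon) that should heterolyse with release of about 26 kcal/mol of ring strain to the achiral enamine/1-aryl-3-methylallyl cation 14, on which all stereoisomers of 12 converge; capture of the cation by the enamine carbon at the benzylic terminus gives 15, which the water formed in the condensation hydrolyses to 16 with release of the amine. The closest known reaction types are the amine-catalysed, stereoablative ring opening and reclosure of donor–acceptor cyclopropanes (including the catalytic enantioselective vinylcyclopropane-to-cyclopentene rearrangement and the iminium-triggered opening of formylcyclopropanes), the SN1-type alpha-alkylation of alpha-branched aldehydes through primary-amine enamines paired with a chiral phosphate, and the acid-accelerated 3-aza-Cope rearrangement; none has been shown on a cyclobutane. The six-membered ring closes by C–C bond formation that is 6-endo at the allyl cation (its C=C stays in the ring) and exo at the enamine, through the boat arrangement that the two-carbon tether and the contact between nitrogen and the tertiary cation terminus enforce. Both stereocentres arise in this closure: the boat places the iminium carbon under the allyl unit on the same face as the (E)-aryl group, which fixes formyl cis to aryl and methyl trans, and the phosphate, hydrogen-bonded to the enamine N–H and ion-paired with the allyl cation, selects which pair of enantiotopic faces combines. The step needs six- over four-ring closure, C- over N-alkylation and cis over trans: ring strain makes return to the cyclobutane uphill, closure at the tertiary terminus by carbon or nitrogen is reversible while C–C formation at the benzylic terminus is not, and the tether secures the cis outcome.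

Step 9
Reactants: 16 cyclohexenecarbaldehyde
Product: 17 6-[(1R,6R)-6-ethenyl-3,6-dimethylcyclohex-2-en-1-yl]-7-methoxy-2H-chromen-2-one
Conditions: Zn, CH2Br2, TiCl4, THF/CH2Cl2, 0 °C to rt
Reagents that add atoms: dibromomethane, BrCBr
Why: Takai–Lombardo methylenation converts hindered, non-enolisable aldehydes into terminal alkenes without touching esters or lactones, so the coumarin survives where a phosphorus ylide might add to it; both stereocentres are untouched.

Step 10
Reactants: 18 7-hydroxy-2H-chromen-2-one (umbelliferone)
Product: 19 7-hydroxy-8-iodo-2H-chromen-2-one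
Conditions: I2 (1.05 equiv), KI, 20% aq. NH3, rt; then 2 M H2SO4
Reagents that add atoms: iodine, II
Why: Electrophilic aromatic iodination of the phenolate, which is most nucleophilic at C8 between the two oxygen-bearing carbons; acidification recloses any opened lactone.

Step 11
Reactants: 19 7-hydroxy-8-iodocoumarin
Product: 20 8-iodo-7-methoxy-2H-chromen-2-one
Conditions: MeI (1.5 equiv), K2CO3 (2 equiv), acetone, 56 °C
Reagents that add atoms: iodomethane, CI
Why: Williamson O-methylation of the phenol; the aryl iodide and the lactone are inert to carbonate in acetone.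

Step 12
Reactants: 17 vinylcyclohexene; 20 8-iodo-7-methoxycoumarin
Product: 21 7-methoxy-8-[(E)-2-[(1R,2R)-2-(7-methoxy-2-oxo-2H-chromen-6-yl)-1,4-dimethylcyclohex-3-en-1-yl]ethenyl]-2H-chromen-2-one (target)
Conditions: Pd(OAc)2 (10 mol %), Bu4NCl (1 equiv), NaHCO3 (2.5 equiv), DMF, 90 °C
Reagents that add atoms: none
Why: Heck reaction under ligand-free phase-transfer conditions, which suit hindered aryl iodides; the vinyl group sits on a quaternary carbon, so beta-hydride elimination can only give the (E)-styryl alkene, the trisubstituted ring alkene does not compete, and both stereocentres are remote from the reacting carbons.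

**Compound list**

1 | 2,3-dimethylmaleic anhydride | CC1=C(C)C(=O)OC1=O | starting material
2 | ethylene | C=C | starting material
3 | cis-1,5-dimethyl-3-oxabicyclo[3.2.0]heptane-2,4-dione (meso) | C[C@@]12CC[C@]1(C)C(=O)OC2=O | intermediate
4 | rac-cis-1,5-dimethyl-3-oxabicyclo[3.2.0]heptan-2-one (one enantiomer drawn) | C[C@@]12CC[C@]1(C)C(=O)OC2 | intermediate
5 | rac-cis-1,5-dimethyl-3-oxabicyclo[3.2.0]heptan-2-ol (anomer mixture) | C[C@@]12CC[C@]1(C)C(O)OC2 | intermediate
6 | rac-cis-2-(hydroxymethyl)-1,2-dimethylcyclobutane-1-carbaldehyde (open form of 5, not isolated) | C[C@@]1(CO)CC[C@]1(C)C=O | intermediate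
7 | rac-cis-(2-ethenyl-1,2-dimethylcyclobutyl)methanol | C[C@@]1(CO)CC[C@]1(C)C=C | intermediate
8 | 5-bromo-2-hydroxy-4-methoxybenzaldehyde | COc1cc(O)c(C=O)cc1Br | starting material
9 | ethyl (E)-3-(5-bromo-2-hydroxy-4-methoxyphenyl)prop-2-enoate (not isolated; isomerises and lactonises) | CCOC(=O)/C=C/c1cc(Br)c(OC)cc1O | intermediate
10 | 6-bromo-7-methoxy-2H-chromen-2-one | COc1cc2oc(=O)ccc2cc1Br | intermediate
11 | rac-cis-6-{(E)-2-[2-(hydroxymethyl)-1,2-dimethylcyclobutyl]ethenyl}-7-methoxy-2H-chromen-2-one | C[C@@]1(CO)CC[C@]1(C)/C=C/c1cc2ccc(=O)oc2cc1OC | intermediate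
12 | rac-cis-2-[(E)-2-(7-methoxy-2-oxo-2H-chromen-6-yl)ethenyl]-1,2-dimethylcyclobutane-1-carbaldehyde (formyl and alkenyl cis) | C[C@@]1(C=O)CC[C@]1(C)/C=C/c1cc2ccc(=O)oc2cc1OC | intermediate
13 | N-benzhydryl iminium ion of 12 (phosphate salt, not isolated) | C[C@@]1(/C=[NH+]/C(c2ccccc2)c2ccccc2)CC[C@]1(C)/C=C/c1cc2ccc(=O)oc2cc1OC | intermediate
14 | ring-opened N-benzhydryl enamine/1-aryl-3-methylallyl cation (achiral, enamine geometry not fixed, not isolated) | CC(CC[C+](C)/C=C/c1cc2ccc(=O)oc2cc1OC)=CNC(c1ccccc1)c1ccccc1 | intermediate
15 | N-benzhydryl iminium ion of 16 (not isolated) | COc1cc2oc(=O)ccc2cc1[C@@H]1C=C(C)CC[C@]1(C)/C=[NH+]/C(c1ccccc1)c1ccccc1 | intermediate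
16 | (1S,2S)-2-(7-methoxy-2-oxo-2H-chromen-6-yl)-1,4-dimethylcyclohex-3-ene-1-carbaldehyde | COc1cc2oc(=O)ccc2cc1[C@@H]1C=C(C)CC[C@]1(C)C=O | intermediate
17 | 6-[(1R,6R)-6-ethenyl-3,6-dimethylcyclohex-2-en-1-yl]-7-methoxy-2H-chromen-2-one | COc1cc2oc(=O)ccc2cc1[C@@H]1C=C(C)CC[C@]1(C)C=C | intermediate
18 | 7-hydroxy-2H-chromen-2-one (umbelliferone) | Oc1ccc2ccc(=O)oc2c1 | starting material
19 | 7-hydroxy-8-iodo-2H-chromen-2-one | Oc1ccc2ccc(=O)oc2c1I | intermediate
20 | 8-iodo-7-methoxy-2H-chromen-2-one | COc1ccc2ccc(=O)oc2c1I | intermediate
21 | 7-methoxy-8-[(E)-2-[(1R,2R)-2-(7-methoxy-2-oxo-2H-chromen-6-yl)-1,4-dimethylcyclohex-3-en-1-yl]ethenyl]-2H-chromen-2-one | COc1cc2oc(=O)ccc2cc1[C@@H]1C=C(C)CC[C@]1(C)/C=C/c1c(OC)ccc2ccc(=O)oc12 | target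

**Step count and risks**

Total: 12 steps. Longest linear sequence: 9 steps (steps 1, 2, 3, 4, 6, 7, 8, 9, 12).

Steps most likely to fail:

1. Step 8 (Proposed new method). The iminium ion may not lower the barrier to heterolysis of the four-membered ring enough, so that conversion stalls or an uncatalysed, unselective thermal background reaction takes over. Closure from an open, non-bridged arrangement would erode the cis selectivity, and loose ion pairing would erode the enantioselectivity. Fallback with known chemistry: starting from 12, the thermal vinylcyclobutane-to-cyclohexene rearrangement (degassed o-dichlorobenzene, 150 °C; homolysis of the doubly activated ring bond and reclosure at the benzylic terminus) should give the cis aldehyde as a racemate, that is 16 together with its mirror image, ent-aldehyde F1. Condensation of the racemate with (1R,2R)-N,N'-dimethyl-1,2-diphenylethane-1,2-diamine (4 Å molecular sieves, CH2Cl2, rt) gives two diastereomeric imidazolidines, aminal F2 from 16 and aminal F3 from F1, which are separated by chromatography or crystallisation. Hydrolysis of F2 (1 M HCl, Et2O, rt) returns to the route at 16.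

2. Step 12. Migratory insertion of the di-ortho-substituted arylpalladium species into a vinyl group flanked by a quaternary carbon may be too slow, so that hydrodehalogenation of 20 and catalyst decay win. Fallback: starting from 16 (step 9 is then skipped), Takai olefination (CrCl2, CHI3, THF, 0 °C) gives the (E)-vinyl iodide F4. Separately, 20 is converted by Miyaura borylation (B2pin2, Pd(dppf)Cl2, KOAc, dioxane, 90 °C) into the pinacol boronate F5. Suzuki–Miyaura coupling of F4 with F5 (Pd(PPh3)4, K3PO4, dioxane/H2O, 60 °C) forms the same styryl bond from the other side and rejoins the route at 21.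

3. Step 4. The lactol, held closed by two adjacent quaternary carbons, may open too slowly, so that the ylide is consumed by deprotonation and decay before olefination. Fallback: starting from 4, LiAlH4 (THF, 0 °C) gives the meso cis-diol F6; monosilylation (NaH, then TBSCl, THF) gives the racemic mono-silyl ether F7; Dess–Martin oxidation gives the silyloxy aldehyde F8; Wittig methylenation (Ph3PCH3Br, KOt-Bu, THF) gives the vinyl silyl ether F9; Bu4NF (THF, rt) removes the silyl group and returns to the route at 7.

**Further compounds**

F1 | step 8 | (1R,2R)-2-(7-methoxy-2-oxo-2H-chromen-6-yl)-1,4-dimethylcyclohex-3-ene-1-carbaldehyde (enantiomer of 16) | COc1cc2oc(=O)ccc2cc1[C@H]1C=C(C)CC[C@@]1(C)C=O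
F2 | step 8 | (4R,5R)-1,3-dimethyl-4,5-diphenylimidazolidine aminal of 16 | COc1cc2oc(=O)ccc2cc1[C@@H]1C=C(C)CC[C@]1(C)C1N(C)[C@H](c2ccccc2)[C@@H](c2ccccc2)N1C
F3 | step 8 | (4R,5R)-1,3-dimethyl-4,5-diphenylimidazolidine aminal of F1 | COc1cc2oc(=O)ccc2cc1[C@H]1C=C(C)CC[C@@]1(C)C1N(C)[C@H](c2ccccc2)[C@@H](c2ccccc2)N1C
F4 | step 12 | 6-[(1R,6S)-6-[(E)-2-iodoethenyl]-3,6-dimethylcyclohex-2-en-1-yl]-7-methoxy-2H-chromen-2-one | COc1cc2oc(=O)ccc2cc1[C@@H]1C=C(C)CC[C@]1(C)/C=C/I
F5 | step 12 | 7-methoxy-8-(4,4,5,5-tetramethyl-1,3,2-dioxaborolan-2-yl)-2H-chromen-2-one | COc1ccc2ccc(=O)oc2c1B1OC(C)(C)C(C)(C)O1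
F6 | step 4 | cis-(1,2-dimethylcyclobutane-1,2-diyl)dimethanol (meso) | C[C@@]1(CO)CC[C@]1(C)CO
F7 | step 4 | rac-cis-[2-({[tert-butyl(dimethyl)silyl]oxy}methyl)-1,2-dimethylcyclobutyl]methanol | C[C@@]1(CO[Si](C)(C)C(C)(C)C)CC[C@]1(C)CO
F8 | step 4 | rac-cis-2-({[tert-butyl(dimethyl)silyl]oxy}methyl)-1,2-dimethylcyclobutane-1-carbaldehyde | C[C@@]1(CO[Si](C)(C)C(C)(C)C)CC[C@]1(C)C=O
F9 | step 4 | rac-cis-tert-butyl[(2-ethenyl-1,2-dimethylcyclobutyl)methoxy]dimethylsilane | C[C@@]1(CO[Si](C)(C)C(C)(C)C)CC[C@]1(C)C=C
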